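**Retrosynthetic overview**
- The target is reached by late convex-face epoxidation of the C8=C9 alkene, after aroylation of the secondary 6-OH of a cis-fused dauc-8-ene-4,6-diol; the phenol is unmasked last.
- The diol comes from a cis-fused 4-hydroxydauc-7-en-6-one by deconjugation of the enone and hydride reduction, which sets C6.
- That hydroxy enone comes from a proposed desymmetrising copper-catalysed homoenolate conjugate addition/aldol, a formal (3+2) annulation of 3,6-dimethylcyclohepta-2,6-dien-1-one with 1-isopropylcyclopropanol. It forms C1–C2, C4–C5 and the cyclopentane, and sets C1, C4 and C5.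
- The dienone comes from 3-methylcyclohex-2-en-1-one by α′-methylation and one-carbon ring expansion; the cyclopropanol comes from methyl isobutyrate.
- Ring order: seven-membered ring first, then the five-membered ring, oxirane last.

**Assumptions and conventions**
- Assumption: the SMILES is taken literally, i.e. a cis-fused hydroazulene with the angular methyl, H-5, the isopropyl group and the epoxide oxygen on one face (the convex face) and the 4-OH and 6-aroyloxy group on the other.
- Assumption: the sense of induction of the proposed catalyst in step 6 cannot be predicted, so the ligand antipode that gives the drawn enantiomer is chosen by screening.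
- Numbering in names (daucane): C1 is the angular carbon bearing CH3; C2 and C3 are the cyclopentane CH2 groups; C4 bears OH and isopropyl; C5 is the ring-fusion CH; C6 is the oxygenated carbon; C7 is CH2; C8 bears CH3; C9; C10 is CH2 bonded to C1. CIP labels at C1 and C5 change along the route only because substituent priorities change; the spatial arrangement set in step 6 is never altered.

**Route**

Step 1
Reactants: 1 3-methylcyclohex-2-en-1-one
Product: 3 3,6-dimethylcyclohex-2-en-1-one (racemic), via lithium dienolate 2 (not isolated)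
Conditions: LiN(iPr)2, THF, −78 °C; MeI, −78 → 0 °C
Reagents that add atoms: iodomethane, CI
Why: Kinetic α′-deprotonation gives the cross-conjugated lithium dienolate, which is C-methylated (enolate alkylation); the new stereocentre is racemic and is erased in step 2.

Step 2
Reactants: 3 3,6-dimethylcyclohex-2-en-1-one
Product: 5 [(2,5-dimethylcyclohexa-1,5-dien-1-yl)oxy]trimethylsilane, via lithium dienolate 4 (not isolated)
Conditions: LiN(iPr)2, THF, −78 °C; Me3SiCl, −78 → 0 °C
Reagents that add atoms: chlorotrimethylsilane, C[Si](C)(C)Cl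
Why: Kinetic α′-deprotonation and O-silylation (silyl enol ether formation) give the 2-silyloxy-1,3-diene regiospecifically.

Step 3
Reactants: 5 [(2,5-dimethylcyclohexa-1,5-dien-1-yl)oxy]trimethylsilane
Product: 6 trimethyl[(3,6-dimethylbicyclo[4.1.0]hept-2-en-1-yl)oxy]silane (racemic)
Conditions: Et2Zn, CH2I2, CH2Cl2, 0 → 23 °C
Reagents that add atoms: diiodomethane, ICI
Why: Simmons–Smith (Furukawa) cyclopropanation is selective for the electron-rich silyl enol ether alkene over the other trisubstituted alkene; the cis-fused cyclopropane is the only possible one and its racemic stereocentres are erased in step 4.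

Step 4
Reactants: 6 trimethyl[(3,6-dimethylbicyclo[4.1.0]hept-2-en-1-yl)oxy]silane
Product: 8 3,6-dimethylcyclohepta-2,6-dien-1-one, via chloro ketone 7 (not isolated)
Conditions: FeCl3 (2.2 equiv), DMF, 0 → 23 °C; then NaOAc, MeOH, reflux
Reagents that add atoms: none
Why: Saegusa–Ito oxidative ring expansion: one-electron oxidation of the silyloxycyclopropane cleaves the internal bond to the tertiary β-keto radical, which takes chlorine from FeCl3, and acetate-mediated dehydrochlorination gives the symmetric cross-conjugated dienone (no stereocentre).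

Step 5
Reactants: 9 methyl 2-methylpropanoate
Product: 10 1-(propan-2-yl)cyclopropan-1-ol
Conditions: EtMgBr (2.4 equiv), Ti(OiPr)4 (0.2 equiv), Et2O, 20 °C; aq. H2SO4
Reagents that add atoms: ethylmagnesium bromide, CC[Mg]Br
Why: Kulinkovich cyclopropanation of the ester by the titanacyclopropane generated from EtMgBr and Ti(OiPr)4; no stereocentre is formed.

Step 6
Reactants: 8 3,6-dimethylcyclohepta-2,6-dien-1-one; 10 1-(propan-2-yl)cyclopropan-1-ol
Product: 13 (1R,4R,5R)-4-hydroxydauc-7-en-6-one, via zinc bis-homoenolate 11 (not isolated), via zinc enolate 12 (not isolated)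
Conditions: 10 (2.4 equiv), Et2Zn (1.2 equiv), THF, 0 → 40 °C; then Cu(OTf)2 (5 mol%), chiral sulfonate-bearing imidazolinium salt (N-heterocyclic carbene precursor, 6 mol%), 8 (1.0 equiv), THF–toluene, −30 → 0 °C; aq. NH4Cl
Reagents that add atoms: none
Why: Proposed new method: a desymmetrising copper-catalysed homoenolate conjugate addition–aldol cyclisation (formal (3+2) annulation). The zinc cyclopropoxide of 10 opens by strain-releasing β-carbon elimination to the homoenolate 11. Transmetallation to the carbene-bound monovalent copper centre, addition at one of the two homotopic β-carbons of 8 (trivalent copper intermediate) and reductive elimination form C1–C2 and the quaternary centre C1 under catalyst control. The zinc enolate 12 then adds to the tethered isopropyl ketone through a zinc-chelated chair (Zimmerman–Traxler) 5-exo transition state; this can close only on the face carrying the tether, giving the cis ring fusion with H-5 syn to the angular methyl, and it places the 4-oxygen syn to C6 and the isopropyl group on the convex face, so C4 and C5 follow from C1. Stoichiometric zinc leaves no proton source, so the enolate is not quenched before aldolisation. Closest known reaction types: enantioselective conjugate addition of cyclopropanol-derived zinc homoenolates to β-monosubstituted acyclic enones, copper–carbene-catalysed conjugate addition of dialkylzinc reagents to β-methyl cyclic enones giving quaternary centres, and tandem conjugate addition–aldol cyclisation of zinc enolates.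

Step 7
Reactants: 13 (1R,4R,5R)-4-hydroxydauc-7-en-6-one
Product: 14 (1R,4R,5R)-4-(trimethylsilyloxy)dauc-7-en-6-one
Conditions: Me3SiOTf, 2,6-lutidine, CH2Cl2, −78 °C
Reagents that add atoms: trimethylsilyl trifluoromethanesulfonate, C[Si](C)(C)OS(=O)(=O)C(F)(F)F
Why: Silyl triflate silylation of the hindered tertiary aldol hydroxyl blocks retro-aldol cleavage, β-elimination and oxa-Michael addition to the enone in the next, basic step; no stereocentre is touched.

Step 8
Reactants: 14 (1R,4R,5R)-4-(trimethylsilyloxy)dauc-7-en-6-one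
Product: 16 (1S,4R,5R)-4-(trimethylsilyloxy)dauc-8-en-6-one, via potassium dienolate 15 (not isolated)
Conditions: KOtBu (3 equiv), tBuOH–THF, 0 °C, 20 min; inverse quench into AcOH–H2O–THF, −40 °C; used crude
Reagents that add atoms: none
Why: Enone deconjugation: thermodynamic γ-deprotonation at C9 gives the extended endocyclic dienolate, whose kinetic protonation at the α-carbon C7 gives the β,γ-enone; the only α′-hydrogen (H-5) is a hindered methine between two fully substituted carbons, so C5 is not epimerised.

Step 9
Reactants: 16 (1S,4R,5R)-4-(trimethylsilyloxy)dauc-8-en-6-one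
Product: 18 (1S,4R,5S,6R)-dauc-8-ene-4,6-diol, via silyl ether alcohol 17 (not isolated)
Conditions: NaBH4, MeOH–THF, −40 °C; then K2CO3 (0.2 equiv), MeOH, 23 °C
Reagents that add atoms: none
Why: Borohydride reduction from the convex face (the side of H-5 and the angular methyl, away from the cyclopentane and its silyloxy group) puts the 6-OH syn to the 4-oxygen, faster than base can reconjugate the alkene; base-catalysed methanolysis then removes the trimethylsilyl ether.

Step 10
Reactants: 18 (1S,4R,5S,6R)-dauc-8-ene-4,6-diol; 19 4-(benzyloxy)benzoyl chloride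
Product: 20 (1S,4R,5S,6R)-4-hydroxydauc-8-en-6-yl 4-(benzyloxy)benzoate
Conditions: Et3N, DMAP (0.2 equiv), CH2Cl2, 0 → 23 °C
Reagents that add atoms: none
Why: DMAP-catalysed acylation is selective for the secondary 6-OH over the hindered tertiary 4-OH, with retention at C6.

Step 11
Reactants: 20 (1S,4R,5S,6R)-4-hydroxydauc-8-en-6-yl 4-(benzyloxy)benzoate
Product: 21 (1S,4R,5S,6R,8R,9S)-8,9-epoxy-4-hydroxydaucan-6-yl 4-(benzyloxy)benzoate
Conditions: mCPBA, NaHCO3, CH2Cl2, 0 °C
Reagents that add atoms: 3-chloroperoxybenzoic acid, OOC(=O)c1cccc(Cl)c1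
Why: Prilezhaev epoxidation of the only alkene from the convex face, anti to the pseudo-axial 6-aroyloxy group and to the cyclopentane, places the oxirane oxygen syn to the angular methyl and sets C8 and C9; the bicarbonate buffer prevents acid-induced opening of the epoxide by the 4-OH.

Step 12
Reactants: 21 (1S,4R,5S,6R,8R,9S)-8,9-epoxy-4-hydroxydaucan-6-yl 4-(benzyloxy)benzoate
Product: 22 (1S,4R,5S,6R,8R,9S)-8,9-epoxy-4-hydroxydaucan-6-yl 4-hydroxybenzoate (CNP0163817.4)
Conditions: H2 (1 atm), Pd/C, EtOAc, 23 °C
Reagents that add atoms: none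
Why: Hydrogenolysis of the aryl benzyl ether; the alkene is already epoxidised, and the non-benzylic trisubstituted epoxide, the ester and the tertiary alcohol are inert under neutral conditions.

**Compound list**
1 | 3-methylcyclohex-2-en-1-one | CC1=CC(=O)CCC1 | starting material
2 | lithium 5-methylcyclohexa-1,5-dien-1-olate | CC1=CC(O[Li])=CCC1 | intermediate
3 | 3,6-dimethylcyclohex-2-en-1-one (racemic) | CC1=CC(=O)C(C)CC1 | intermediate
4 | lithium 2,5-dimethylcyclohexa-1,5-dien-1-olate | CC1=CC(O[Li])=C(C)CC1 | intermediate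
5 | [(2,5-dimethylcyclohexa-1,5-dien-1-yl)oxy]trimethylsilane | CC1=CC(O[Si](C)(C)C)=C(C)CC1 | intermediate
6 | trimethyl[(3,6-dimethylbicyclo[4.1.0]hept-2-en-1-yl)oxy]silane (racemic, cis-fused cyclopropane) | CC1=CC2(O[Si](C)(C)C)CC2(C)CC1 | intermediate
7 | 6-chloro-3,6-dimethylcyclohept-2-en-1-one (racemic) | CC1=CC(=O)CC(C)(Cl)CC1 | intermediate
8 | 3,6-dimethylcyclohepta-2,6-dien-1-one | CC1=CC(=O)C=C(C)CC1 | intermediate
9 | methyl 2-methylpropanoate | COC(=O)C(C)C | starting material
10 | 1-(propan-2-yl)cyclopropan-1-ol | CC(C)C1(O)CC1 | intermediate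
11 | bis(4-methyl-3-oxopentyl)zinc | CC(C)C(=O)CC[Zn]CCC(=O)C(C)C | intermediate
12 | (4-methyl-3-oxopentyl)zinc enolate of 3,6-dimethyl-3-(4-methyl-3-oxopentyl)cyclohepta-1,6-dien-1-ol (quaternary centre as drawn) | CC(C)C(=O)CC[C@@]1(C)CCC(C)=CC(O[Zn]CCC(=O)C(C)C)=C1 | intermediate
13 | (1R,4R,5R)-4-hydroxydauc-7-en-6-one (cis-fused; 4-OH syn to C6, isopropyl syn to H-5 and the angular methyl) | CC(C)[C@]1(O)CC[C@@]2(C)CCC(C)=CC(=O)[C@H]21 | intermediate
14 | (1R,4R,5R)-4-(trimethylsilyloxy)dauc-7-en-6-one | CC(C)[C@]1(O[Si](C)(C)C)CC[C@@]2(C)CCC(C)=CC(=O)[C@H]21 | intermediate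
15 | potassium 4-(trimethylsilyloxy)dauca-6,8-dien-6-olate (configuration as in 14) | CC(C)[C@]1(O[Si](C)(C)C)CC[C@@]2(C)CC=C(C)C=C(O[K])[C@H]21 | intermediate
16 | (1S,4R,5R)-4-(trimethylsilyloxy)dauc-8-en-6-one | CC(C)[C@]1(O[Si](C)(C)C)CC[C@@]2(C)CC=C(C)CC(=O)[C@H]21 | intermediate
17 | (1S,4R,5S,6R)-4-(trimethylsilyloxy)dauc-8-en-6-ol | CC(C)[C@]1(O[Si](C)(C)C)CC[C@@]2(C)CC=C(C)C[C@@H](O)[C@H]21 | intermediate
18 | (1S,4R,5S,6R)-dauc-8-ene-4,6-diol (syn-1,3-diol) | CC(C)[C@]1(O)CC[C@@]2(C)CC=C(C)C[C@@H](O)[C@H]21 | intermediate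
19 | 4-(benzyloxy)benzoyl chloride | O=C(Cl)c1ccc(OCc2ccccc2)cc1 | starting material
20 | (1S,4R,5S,6R)-4-hydroxydauc-8-en-6-yl 4-(benzyloxy)benzoate | CC(C)[C@]1(O)CC[C@@]2(C)CC=C(C)C[C@@H](OC(=O)c3ccc(OCc4ccccc4)cc3)[C@H]21 | intermediate
21 | (1S,4R,5S,6R,8R,9S)-8,9-epoxy-4-hydroxydaucan-6-yl 4-(benzyloxy)benzoate | CC(C)[C@]1(O)CC[C@@]2(C)C[C@@H]3O[C@]3(C)C[C@@H](OC(=O)c3ccc(OCc4ccccc4)cc3)[C@H]21 | intermediate
22 | (1S,4R,5S,6R,8R,9S)-8,9-epoxy-4-hydroxydaucan-6-yl 4-hydroxybenzoate | CC(C)[C@]1(O)CC[C@@]2(C)C[C@@H]3O[C@]3(C)C[C@@H](OC(=O)c3ccc(O)cc3)[C@H]21 | target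

**Step count and risks**
Total steps: 12. Longest linear sequence: 11 steps (1 to 22 through steps 1–4 and 6–12; step 5 is a one-step branch).

The three steps most likely to fail:

Step 6 (proposed new annulation). The risks are slow homoenolate transfer from zinc to copper, low enantioselectivity at the quaternary centre, and a second addition to the remaining enone. The fallback uses known chemistry, sets out from 8 and comes back at 13. Copper-catalysed asymmetric conjugate addition of (4-methylpent-3-en-1-yl)magnesium bromide (Cu(OTf)2, chiral imidazolium carbene precursor, Et2O, −30 °C), a known reaction type for β-methyl cycloalkenones, gives (S)-3,6-dimethyl-6-(4-methylpent-3-en-1-yl)cyclohept-2-en-1-one F1. mCPBA epoxidises only the electron-rich side-chain alkene to give (6R)-6-[2-(3,3-dimethyloxiran-2-yl)ethyl]-3,6-dimethylcyclohept-2-en-1-one F2 (both oxirane epimers serve). Meinwald rearrangement (BF3·OEt2, CH2Cl2, −78 °C, hydride shift to the tertiary cation) gives the 1,6-diketone (R)-3,6-dimethyl-6-(4-methyl-3-oxopentyl)cyclohept-2-en-1-one F3. Reversible base-mediated intramolecular aldol addition (KOtBu 0.2 equiv, THF–tBuOH, −20 °C) then closes the cyclopentanol to 13; this closure is under thermodynamic rather than regiospecific control.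

Step 8 (deconjugation). The risks are loss of the silyl ether, β-elimination through the C5 enolate, and partial γ-protonation back to the conjugated enone. The fallback sets out from 14 and comes back at 18, avoiding alkoxide base altogether. Soft enolisation with tBuMe2SiOTf and Et3N (CH2Cl2, 0 °C) traps the extended dienol ether (1S,4R,5S)-6-(tert-butyldimethylsilyloxy)-4-(trimethylsilyloxy)dauca-6,8-diene F4. Fluoride-triggered protodesilylation (Bu4NF, AcOH, THF, −78 °C) protonates the dienolate at C7 and frees the tertiary alcohol, giving (1S,4R,5R)-4-hydroxydauc-8-en-6-one F5. Chelation-controlled Narasaka–Prasad reduction (Et2BOMe, NaBH4, THF–MeOH, −78 °C) then gives the syn-diol 18 directly.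

Step 11 (epoxidation face selectivity). If the peracid attacks mainly the face of the aroyloxy group, the fallback sets out from 20 and comes back at 21. N-Bromosuccinimide in aqueous THF gives the trans bromohydrin (1S,4R,5S,6R,8R,9R)-9-bromo-4,8-dihydroxydaucan-6-yl 4-(benzyloxy)benzoate F6: the bromonium ion forms on the face preferred by electrophiles and water opens it at the tertiary C8 from the opposite face. DBU (CH2Cl2, 23 °C) closes the oxirane with inversion at C9, so the oxygen ends on the face opposite to the one direct epoxidation took, giving 21.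

**Further compounds**
F1 | step 6 | (S)-3,6-dimethyl-6-(4-methylpent-3-en-1-yl)cyclohept-2-en-1-one | CC(C)=CCC[C@@]1(C)CCC(C)=CC(=O)C1
F2 | step 6 | (6R)-6-[2-(3,3-dimethyloxiran-2-yl)ethyl]-3,6-dimethylcyclohept-2-en-1-one (oxirane epimers) | CC1(C)OC1CC[C@@]1(C)CCC(C)=CC(=O)C1
F3 | step 6 | (R)-3,6-dimethyl-6-(4-methyl-3-oxopentyl)cyclohept-2-en-1-one | CC(C)C(=O)CC[C@@]1(C)CCC(C)=CC(=O)C1
F4 | step 8 | (1S,4R,5S)-6-(tert-butyldimethylsilyloxy)-4-(trimethylsilyloxy)dauca-6,8-diene | CC(C)[C@]1(O[Si](C)(C)C)CC[C@@]2(C)CC=C(C)C=C(O[Si](C)(C)C(C)(C)C)[C@H]21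
F5 | step 8 | (1S,4R,5R)-4-hydroxydauc-8-en-6-one | CC(C)[C@]1(O)CC[C@@]2(C)CC=C(C)CC(=O)[C@H]21
F6 | step 11 | (1S,4R,5S,6R,8R,9R)-9-bromo-4,8-dihydroxydaucan-6-yl 4-(benzyloxy)benzoate | CC(C)[C@]1(O)CC[C@@]2(C)C[C@@H](Br)[C@](C)(O)C[C@@H](OC(=O)c3ccc(OCc4ccccc4)cc3)[C@H]21
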